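All runs were computed for substances that don't exist, and the scatter is random.

5 questions stand on 4 flasks that differ only in how the charge goes in, and the earlier runs show which clock to hold the feed against.

| flask | starting material | partner | capture agent | remark | time |
|---|---|---|---|---|---|
| alder | 20 mM | 24 mM | 20 mM | run made earlier |  |
| larch | 10 mM | 24 mM | 20 mM | run made earlier |  |
| Monday's | 20 mM | 24.0 mM | 20.0 mM | everything together at the start | 15 min |
| Tuesday's | 20 mM | 24.0 mM (fed, over 3.0 min) | 20.0 mM | all else is in the flask from the start; the feed brings no volume worth counting | 15 min |
| Thursday's | 20 mM (in portions, 2, over 3.0 min) | 24.0 mM | 20.0 mM | first portion at the start, last at 3.0 min | 15 min |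
| Sunday's | 20 mM (fed, over 3.0 min) | 24.0 mM | 20.0 mM | all else is in the flask from the start; the feed brings no volume worth counting | 15 min |

- alder (time / min: target / %, starting material / %): 0.500: 45.1, 24.9; 1.33: 66.4, 9.5; 2.50: 71.7, 4.5; 4.00: 75.5, 0; 5.00: 72.8, 2.4; 8.00: 74.9, 0; 10.0: 77.2, 0
- larch (time / min: target / %, starting material / %): 0.167: 20.1, 52.1; 0.500: 53.2, 21.1; 0.833: 66.6, 10.7; 1.33: 73.1, 7.6; 2.00: 79.6, 2.2; 2.50: 82.0, 0.7; 3.00: 80.5, 0.1

(each reading ± 1 percentage point)

- which flask leads in amount of target, in percent of the starting material charged ("all alike" within 1.5 percentage points) (Monday's / Tuesday's / Thursday's / Sunday's / all alike)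
- how much target is there at the end, in percent of the starting material charged: Monday's
- how much target is there at the end, in percent of the starting material charged: Tuesday's
- how much target is there at the end, in percent of the starting material charged: Thursday's
- how much target is there at the end, in percent of the starting material charged: Sunday's

In the larch run starting material falls with a pseudo-first-order constant, called the pull here, of 3.11 min⁻¹ up to 0.500 min, but of 1.23 min⁻¹ from there to 1.33 min. The pull has dropped to 39.5% of its early value, while 10 mM of starting material, taken one to one, can bring 24 mM of partner no lower than 58.3%. So the pull fades faster than consumption accounts for, and between the midpoints of those intervals it fades at 1.40 min⁻¹. Times the 3.0 min of a feed this makes 4.19, the overlap number: how many fade times a slow addition lasts.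

By this reckoning, starting material fed steadily into Sunday's fading pull meets it for about 23.9% of the feed, and that share, taken as target in percent of the charge, is the figure for Sunday's. Thursday's second portion is reckoned to meet 1.51% of the pull, hardly any, and its first portion is the larch recipe, so Thursday's is reckoned at about 40.2%. Monday's repeats the alder recipe, whose last reading is 77.2%. One number is not enough, though. Tuesday's has the same 4.19, but if the pull belongs to partner, the fading side is the one fed, and the number gives no figure; Tuesday's is placed between Monday's and Thursday's.

The forecast differs from this reckoning: it reads 75%, 48%, 78% and 82% in the order Monday's, Tuesday's, Thursday's, Sunday's, with Sunday's ahead, holding that “the loss is real and worsens” as starting material outweighs partner.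

The flasks give 75.8%, 64.0%, 44.0% and 22.9% in that order, and Monday's leads.

    partner + target ⇌ idle adduct, settled at all times (K = 210 M⁻¹)
    open intermediate + capture agent → trapped intermediate (k = 0.510 M⁻¹ s⁻¹)
    open intermediate + second intermediate → target (k = 21.0 M⁻¹ s⁻¹)
    2 second intermediate → homo product (k = 12.0 M⁻¹ s⁻¹)
    starting material ⇌ open intermediate (K = 1.40, k = 0.0860 s⁻¹)
    partner → second intermediate (k = 0.0540 s⁻¹)

Sunday's, with overlap number 4.19, stands at 22.9% against the reckoned 23.9%, and Thursday's at 44.0% against 40.2%. The neighbouring flask is Sunday's with the feed stretched from 3.0 min to 9.00 min, all else held. Its overlap number is 12.6, so the same reckoning puts its target at 7.94%. That flask ends with 10.8% of target.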